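Readings and results are calculated with constants of no real substance.

| flask | substrate | partner | remark | time |
|---|---|---|---|---|
| north-west | 0.14 M | 0.15 M | run made earlier |  |
| north | 0.22 M | 0.15 M | run made earlier |  |
| flask | 0.10 M | 0.150 M |  | 12 d |

- north-west (time / d: target / %): 0.125: 9.5; 0.333: 8.0; 0.833: 5.1; 2.08: 1.7; 5.00: 0.5; 12.0: 0.2
- north (time / d: target / %): 0.125: 7.9; 0.333: 5.9; 0.833: 3.7; 2.08: 0.8; 5.00: 0; 12.0: 0

(readings scatter by 0.3 percentage points)

1. the moment within 12 d at which there is most target
2. the amount of target, in percent of the substrate charged, at that time
3. the first time at which target reaches 6.9 %, in the same percent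



1. I choose to reckon the flask from where it stops. My quantity is the ceiling c, the share of the charged substrate that the partner can carry through, taken as the smaller of one and partner charge over substrate charge: in the flask 100 %. This assumes one partner per substrate, which is my assumption, since no reading shows partner.

2. First instants: both earlier runs read less at their second reading than at their first, at 0.125 d, so the target's rise is unread. The north-west run has c = 100 %, the same as the flask. In the north run c = 68.2 %, with partner as limiting reagent, and the first reading is 7.9 % against 9.5 % in the north-west run. So I take the north-west run as my guide and, as my own estimate, put the flask's peak near 0.125 d, at about 9.5 %. With that rise unread, I give no time for the level asked.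

3. Middle: the north-west readings fall from 9.5 % to 1.7 % by 2.08 d. This reads as a decay constant of 0.880 d⁻¹, a half-life of 0.788 d, carrying the scatter of the readings.

4. End: that half-life is far shorter than 12 d, so I expect hardly any target in the flask by then; the north-west run reads 0.2 % there. With c at 100 %, substrate is the flask's limiting reagent, and partner should keep 33.3 % of its charge.

5. The forecast gives 0.09 d (0.03 d to 0.15 d), 10.7 % (9.7 % to 12 %) and 0.7 h (0.2 h to 1.6 h), reasoning that “The rise is unobserved, but it must be essentially over by 0.125 d”. My peak is later and lower.

6. The flask holds most target, 9.85 %, at 0.144 d, and first reaches the level asked at 0.932 h.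

    substrate + partner → intermediate + by-product (k = 2.03 M⁻¹ h⁻¹)
    intermediate ⇌ target (K = 0.733, k = 12.4 h⁻¹)
    intermediate ⇌ isomer of the product (K = 2.70, k = 0.960 h⁻¹)
    target → over-reaction product (k = 0.349 h⁻¹)

7. At 12.0 d the flask holds over-reaction product >99.9 % and partner 33 % of its charge, against c = 100 % and the reckoned 33.3 %. The neighbour flask with 0.060 M of partner has c = 60.0 %, so partner is its limiting reagent. Its target peaks at 5.09 %. At 12.0 d it holds partner 0 % of its charge and substrate 40 % of the substrate charged, and its over-reaction product stands at 60.0 % of the substrate charged.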